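**One-step ceiling.** A one-step world, substrate plus coupling partner to product, puts the ceiling at the smaller charge: 23.8% of the substrate in Monday's flask and 75.4% in Tuesday's. The readings stop far lower. Monday's readings average 7.50% from 2.50 h on, and Tuesday's readings average 19.3% from 4.00 h on.

in all of them: substrate 0.13 M

| charge | coupling partner | remark | time |
|---|---|---|---|
| Monday's | 0.031 M | run made earlier |  |
| Tuesday's | 0.098 M | run made earlier |  |
| green | 0.156 M |  | 20 h |
| blue | 0.0500 M |  | 20 h |

| run | time / h | product / % |
|---|---|---|
| Monday's | 2.50 | 7 |
| Monday's | 5.00 | 7 |
| Monday's | 8.00 | 9 |
| Monday's | 10.0 | 7 |
| Tuesday's | 1.33 | 15 |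
| Tuesday's | 4.00 | 21 |
| Tuesday's | 6.00 | 19 |
| Tuesday's | 10.0 | 18 |

(scatter of a reading: 1.5 percentage points)

- the winner by amount of product, in percent of the substrate charged; "neither" if no more than 2 percentage points parts them (green / blue / neither)
- how much product is there at the end, in percent of the substrate charged: green
- how much product is there at the end, in percent of the substrate charged: blue



**Plateau constant.** Let K, the equilibrium constant of the coupling, be product over uncoupled substrate times unused coupling partner, in molar amounts at the plateau. Monday's readings give 3.82 L mol⁻¹ and Tuesday's give 3.29 L mol⁻¹. Their mean, 3.55 L mol⁻¹, is the plateau constant, a reading that carries the scatter of the runs.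

**Outcome reversed.** While product stays a small correction to the charges, its share of the substrate is about K times the partner charge. A gap as small as 2 percentage points between green and blue then asks for K near 0.189 L mol⁻¹, and the reading stands far above that. My own reckoning solves the full balance with K and gives green 29.5% and blue 11.2%.

**The forecast.** It names green as the winner, with green at 28% and blue at 11%, on the ground that “the plateau depends on the coupling partner concentration”. My green figure lies above its green figure.

**The result.** Green ends at 29.2% and blue at 11.1%, so green gives more.

    substrate → intermediate (k = 5.30 h⁻¹)
    coupling partner + intermediate ⇌ product (K = 3.50 L mol⁻¹, k = 2.90 L mol⁻¹ h⁻¹)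

**The way back.** At 20.0 h green holds 0% substrate and 70.8% intermediate, so the uncoupled substrate in K is intermediate. The main reason green stops there is the undoing of product. Without that step the same flask gives 95.4%, and the forecast's green figure fails. With the way back in place, K puts a neighbour of green, charged with 0.62 M of coupling partner, at 65.5%, and that flask ends at 65.2%.

(The earlier runs and the new flask are simulated from invented constants, and the scatter is random.)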